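**Retrosynthetic overview**
- The depside ester C(=O)–O bond is cut last-but-one, giving an A-ring acid (2-benzyloxy-6-heptyl-4-methoxybenzoic acid) and a B-ring phenol (benzyl 4-hydroxy-2-methoxy-6-pentylbenzoate). One final hydrogenolysis removes both benzyl groups.
- Each benzene ring comes from a methyl 6-alkyl-2,4-dihydroxybenzoate, made by aromatising a 6-alkyl-cyclohexane-1,3-dione-carboxylate.
- Key C–C bond: intermolecular Michael addition of dimethyl malonate to an (E)-alk-3-en-2-one, followed in the same pot by intramolecular Claisen (Dieckmann) ring closure.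
- Ring order: the heptyl A-ring is built and tailored first (4-OMe, 2-OBn, CO2H), then the pentyl B-ring (4-OBn, 2-OMe, CO2H, then 4-OH/CO2Bn), then the two are coupled.
- Enones: (E)-undec-3-en-2-one from octanal by Wittig olefination; (E)-non-3-en-2-one is bought.

Assumption: the target SMILES has no stereocentre, so the compound is achiral and no stereocontrol is needed. The sp3 centres of the cyclohexenone intermediates are racemic and are erased on aromatisation. Compounds are numbered in the order they appear in the forward route.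

**Route**

Step 1
Reactants: 1 octanal; 2 (acetylmethylene)triphenylphosphorane [1-(triphenyl-λ5-phosphanylidene)propan-2-one]
Product: 3 (E)-undec-3-en-2-one
Conditions: 2 (1.1 equiv), CH2Cl2, reflux, 16 h
Reagents that add atoms: none
Why: Wittig olefination with a ketone-stabilised ylide gives the conjugated methyl ketone cleanly and with high E selectivity, without self-aldol of the aldehyde.

Step 2
Reactants: 3 (E)-undec-3-en-2-one; 4 dimethyl malonate
Product: 6 methyl 6-heptyl-2-hydroxy-4-oxocyclohex-2-ene-1-carboxylate, via Michael adduct 5 (not isolated)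
Conditions: NaOMe (1.2 equiv), MeOH, rt then reflux, 4 h; aq. HCl, 0 °C
Reagents that add atoms: none
Why: Intermolecular Michael addition of the malonate anion to the enone β-carbon is followed by Dieckmann (intramolecular Claisen) condensation of the methyl-ketone enolate onto one ester, driven by the stable 1,3-dione enolate; the two new sp3 centres form racemically and are destroyed in step 3.

Step 3
Reactants: 6 methyl 6-heptyl-2-hydroxy-4-oxocyclohex-2-ene-1-carboxylate
Product: 8 methyl 6-heptyl-2,4-dihydroxybenzoate, via bromo-dione 7 (not isolated)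
Conditions: Br2 (1.0 equiv), DMF, 0 °C, 1 h; then 80 °C, 12 h
Reagents that add atoms: bromine, BrBr (its Br is carried only in intermediate 7; none of it remains in 8)
Why: Oxidative aromatisation by α-bromination of the enolised 1,3-dione at C-3, then vinylogous dehydrobromination and tautomerisation to the resorcylate.

Step 4
Reactants: 8 methyl 6-heptyl-2,4-dihydroxybenzoate
Product: 9 methyl 6-heptyl-2-hydroxy-4-methoxybenzoate
Conditions: MeI (1.1 equiv), K2CO3 (1.2 equiv), acetone, reflux
Reagents that add atoms: iodomethane, CI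
Why: Regioselective Williamson etherification, because the 4-OH is the more acidic and free phenol while the 2-OH is hydrogen-bonded to the ester carbonyl and stays unreacted with one equivalent of MeI.

Step 5
Reactants: 9 methyl 6-heptyl-2-hydroxy-4-methoxybenzoate
Product: 10 methyl 2-(benzyloxy)-6-heptyl-4-methoxybenzoate
Conditions: BnBr (1.3 equiv), K2CO3 (2 equiv), DMF, 60 °C
Reagents that add atoms: benzyl bromide, BrCc1ccccc1
Why: Williamson etherification in DMF with heating overcomes the chelation of the 2-OH and masks it as a hydrogenolysable benzyl ether.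

Step 6
Reactants: 10 methyl 2-(benzyloxy)-6-heptyl-4-methoxybenzoate
Product: 11 2-(benzyloxy)-6-heptyl-4-methoxybenzoic acid
Conditions: KOH (excess), DMSO/H2O 4:1, 90 °C; aq. HCl, 0 °C
Reagents that add atoms: potassium hydroxide, [K+].[OH-]
Why: Saponification of the di-ortho-substituted methyl ester with poorly solvated hydroxide in aqueous DMSO, under which the aryl benzyl and methyl ethers are inert.

Step 7
Reactants: 12 (E)-non-3-en-2-one; 4 dimethyl malonate
Product: 14 methyl 2-hydroxy-4-oxo-6-pentylcyclohex-2-ene-1-carboxylate, via Michael adduct 13 (not isolated)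
Conditions: NaOMe (1.2 equiv), MeOH, rt then reflux, 4 h; aq. HCl, 0 °C
Reagents that add atoms: none
Why: The same intermolecular Michael addition and Dieckmann (intramolecular Claisen) ring closure as step 2; the new sp3 centres are racemic and are removed in step 8.

Step 8
Reactants: 14 methyl 2-hydroxy-4-oxo-6-pentylcyclohex-2-ene-1-carboxylate
Product: 16 methyl 2,4-dihydroxy-6-pentylbenzoate, via bromo-dione 15 (not isolated)
Conditions: Br2 (1.0 equiv), DMF, 0 °C, 1 h; then 80 °C, 12 h
Reagents that add atoms: bromine, BrBr (its Br is carried only in intermediate 15; none of it remains in 16)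
Why: Bromination–dehydrobromination aromatisation of the dihydroresorcylate, as in step 3.

Step 9
Reactants: 16 methyl 2,4-dihydroxy-6-pentylbenzoate
Product: 17 methyl 4-(benzyloxy)-2-hydroxy-6-pentylbenzoate
Conditions: BnBr (1.05 equiv), K2CO3 (1.1 equiv), acetone, reflux
Reagents that add atoms: benzyl bromide, BrCc1ccccc1
Why: Regioselective Williamson etherification of the free 4-OH, the chelated 2-OH being much less nucleophilic under these mild conditions.

Step 10
Reactants: 17 methyl 4-(benzyloxy)-2-hydroxy-6-pentylbenzoate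
Product: 18 methyl 4-(benzyloxy)-2-methoxy-6-pentylbenzoate
Conditions: MeI (3 equiv), K2CO3 (3 equiv), DMF, 40 °C
Reagents that add atoms: iodomethane, CI
Why: Forcing Williamson methylation in DMF alkylates the remaining hydrogen-bonded 2-OH, the only nucleophilic site left.

Step 11
Reactants: 18 methyl 4-(benzyloxy)-2-methoxy-6-pentylbenzoate
Product: 19 4-(benzyloxy)-2-methoxy-6-pentylbenzoic acid
Conditions: KOH (excess), DMSO/H2O 4:1, 90 °C; aq. HCl, 0 °C
Reagents that add atoms: potassium hydroxide, [K+].[OH-]
Why: Saponification of the hindered methyl ester as in step 6, with both ethers stable to base.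

Step 12
Reactants: 19 4-(benzyloxy)-2-methoxy-6-pentylbenzoic acid
Product: 20 4-hydroxy-2-methoxy-6-pentylbenzoic acid
Conditions: H2 (1 atm), 10% Pd/C, EtOAc, rt
Reagents that add atoms: none
Why: Catalytic hydrogenolysis cleaves the aryl benzyl ether under neutral conditions that leave the acid, the methyl ether and the arene untouched.

Step 13
Reactants: 20 4-hydroxy-2-methoxy-6-pentylbenzoic acid
Product: 21 benzyl 4-hydroxy-2-methoxy-6-pentylbenzoate
Conditions: BnBr (1.05 equiv), KHCO3 (1.2 equiv), DMF, rt to 40 °C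
Reagents that add atoms: benzyl bromide, BrCc1ccccc1
Why: Chemoselective SN2 O-alkylation of the carboxylate, since bicarbonate deprotonates the acid (pKa about 4) but not the phenol (pKa about 9).

Step 14
Reactants: 11 2-(benzyloxy)-6-heptyl-4-methoxybenzoic acid; 21 benzyl 4-hydroxy-2-methoxy-6-pentylbenzoate
Product: 23 benzyl 4-{[2-(benzyloxy)-6-heptyl-4-methoxybenzoyl]oxy}-2-methoxy-6-pentylbenzoate, via mixed anhydride 22 (not isolated)
Conditions: TFAA (4 equiv), dry toluene, rt, 4 h
Reagents that add atoms: trifluoroacetic anhydride, O=C(OC(=O)C(F)(F)F)C(F)(F)F (its CF3CO group is carried only in intermediate 22; none of it remains in 23)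
Why: Mixed-anhydride esterification, in which the hindered electron-rich acid forms an acyl trifluoroacetate that acylates the only free phenol of 21 through an acylium-like species little affected by the two ortho substituents.

Step 15
Reactants: 23 benzyl 4-{[2-(benzyloxy)-6-heptyl-4-methoxybenzoyl]oxy}-2-methoxy-6-pentylbenzoate
Product: 24 4-[(2-heptyl-6-hydroxy-4-methoxybenzoyl)oxy]-2-methoxy-6-pentylbenzoic acid
Conditions: H2 (1 atm), 10% Pd/C, EtOAc, rt
Reagents that add atoms: none
Why: Global hydrogenolysis removes the benzyl ester and the benzyl ether in one neutral step that does not touch the aryl ester (depside) linkage.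

**Compound list**

1 | octanal | CCCCCCCC=O | starting material
2 | (acetylmethylene)triphenylphosphorane, 1-(triphenyl-λ5-phosphanylidene)propan-2-one | CC(=O)C=P(c1ccccc1)(c1ccccc1)c1ccccc1 | starting material
3 | (E)-undec-3-en-2-one | CCCCCCC/C=C/C(C)=O | intermediate
4 | dimethyl malonate | COC(=O)CC(=O)OC | starting material
5 | dimethyl 2-(2-oxoundecan-4-yl)propanedioate (racemic Michael adduct) | CCCCCCCC(CC(C)=O)C(C(=O)OC)C(=O)OC | intermediate (not isolated)
6 | methyl 6-heptyl-2-hydroxy-4-oxocyclohex-2-ene-1-carboxylate (racemic, diastereomer and tautomer mixture) | CCCCCCCC1CC(=O)C=C(O)C1C(=O)OC | intermediate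
7 | methyl 3-bromo-6-heptyl-2-hydroxy-4-oxocyclohex-2-ene-1-carboxylate (racemic) | CCCCCCCC1CC(=O)C(Br)=C(O)C1C(=O)OC | intermediate (not isolated)
8 | methyl 6-heptyl-2,4-dihydroxybenzoate | CCCCCCCc1cc(O)cc(O)c1C(=O)OC | intermediate
9 | methyl 6-heptyl-2-hydroxy-4-methoxybenzoate | CCCCCCCc1cc(OC)cc(O)c1C(=O)OC | intermediate
10 | methyl 2-(benzyloxy)-6-heptyl-4-methoxybenzoate | CCCCCCCc1cc(OC)cc(OCc2ccccc2)c1C(=O)OC | intermediate
11 | 2-(benzyloxy)-6-heptyl-4-methoxybenzoic acid | CCCCCCCc1cc(OC)cc(OCc2ccccc2)c1C(=O)O | intermediate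
12 | (E)-non-3-en-2-one | CCCCC/C=C/C(C)=O | starting material
13 | dimethyl 2-(2-oxononan-4-yl)propanedioate (racemic Michael adduct) | CCCCCC(CC(C)=O)C(C(=O)OC)C(=O)OC | intermediate (not isolated)
14 | methyl 2-hydroxy-4-oxo-6-pentylcyclohex-2-ene-1-carboxylate (racemic, diastereomer and tautomer mixture) | CCCCCC1CC(=O)C=C(O)C1C(=O)OC | intermediate
15 | methyl 3-bromo-2-hydroxy-4-oxo-6-pentylcyclohex-2-ene-1-carboxylate (racemic) | CCCCCC1CC(=O)C(Br)=C(O)C1C(=O)OC | intermediate (not isolated)
16 | methyl 2,4-dihydroxy-6-pentylbenzoate | CCCCCc1cc(O)cc(O)c1C(=O)OC | intermediate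
17 | methyl 4-(benzyloxy)-2-hydroxy-6-pentylbenzoate | CCCCCc1cc(OCc2ccccc2)cc(O)c1C(=O)OC | intermediate
18 | methyl 4-(benzyloxy)-2-methoxy-6-pentylbenzoate | CCCCCc1cc(OCc2ccccc2)cc(OC)c1C(=O)OC | intermediate
19 | 4-(benzyloxy)-2-methoxy-6-pentylbenzoic acid | CCCCCc1cc(OCc2ccccc2)cc(OC)c1C(=O)O | intermediate
20 | 4-hydroxy-2-methoxy-6-pentylbenzoic acid | CCCCCc1cc(O)cc(OC)c1C(=O)O | intermediate
21 | benzyl 4-hydroxy-2-methoxy-6-pentylbenzoate | CCCCCc1cc(O)cc(OC)c1C(=O)OCc1ccccc1 | intermediate
22 | 2-(benzyloxy)-6-heptyl-4-methoxybenzoic trifluoroacetic anhydride | CCCCCCCc1cc(OC)cc(OCc2ccccc2)c1C(=O)OC(=O)C(F)(F)F | intermediate (not isolated)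
23 | benzyl 4-{[2-(benzyloxy)-6-heptyl-4-methoxybenzoyl]oxy}-2-methoxy-6-pentylbenzoate | CCCCCCCc1cc(OC)cc(OCc2ccccc2)c1C(=O)Oc1cc(CCCCC)c(C(=O)OCc2ccccc2)c(OC)c1 | intermediate
24 | 4-[(2-heptyl-6-hydroxy-4-methoxybenzoyl)oxy]-2-methoxy-6-pentylbenzoic acid (CNP0341430.0, achiral) | CCCCCCCc1cc(OC)cc(O)c1C(=O)Oc1cc(CCCCC)c(C(=O)O)c(OC)c1 | target

**Totals and risks**

Total step count: 15. Longest linear sequence: 9 steps (12 → 14 → 16 → 17 → 18 → 19 → 20 → 21 → 23 → 24; steps 7–15). The A-ring branch (steps 1–6) is convergent with it.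

Most likely to fail:

Step 3 (aromatisation). One equivalent of bromine can leave a mixture of unreacted dione, resorcylate and ring-brominated resorcylate. The fallback sets out from 6. It is deliberately over-brominated (Br2, 3.1 equiv, AcOH, rt to 60 °C) to the fully aromatic methyl 3,5-dibromo-6-heptyl-2,4-dihydroxybenzoate F1. Both aryl bromides are then removed by hydrogenolysis (H2, 10% Pd/C, NaOAc, MeOH, rt), which comes back to the route at 8.

Step 13 (carboxylate versus phenol benzylation). Some phenol O-benzylation or dibenzylation may occur. The fallback sets out from 20 and masks the phenol first. Ac2O in pyridine at rt, with aqueous work-up, gives 4-acetoxy-2-methoxy-6-pentylbenzoic acid F2. BnBr with KHCO3 in DMF at rt gives benzyl 4-acetoxy-2-methoxy-6-pentylbenzoate F3. Methanolysis of the aryl acetate (cat. K2CO3, MeOH, 0 °C) leaves the di-ortho-substituted benzyl ester untouched and comes back to the route at 21.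

Step 14 (depside coupling of two hindered partners). The mixed anhydride may react sluggishly, or the acidic medium may cause side reactions. The fallback sets out from 11, uses 21 as the partner, and comes back to the route only at the target 24. Hydrogenolysis of 11 (H2, Pd/C, EtOAc) gives 6-heptyl-2-hydroxy-4-methoxybenzoic acid F4. Acetone, TFAA and TFA (0 °C to rt) close it to the acetonide 5-heptyl-7-methoxy-2,2-dimethyl-4H-1,3-benzodioxin-4-one F5. Irradiation of F5 with 21 (300 nm, CH2Cl2, rt) generates a quinone ketene that the phenol traps, giving benzyl 4-[(6-heptyl-2-hydroxy-4-methoxybenzoyl)oxy]-2-methoxy-6-pentylbenzoate F6. Hydrogenolysis of its benzyl ester (H2, Pd/C, EtOAc, rt) gives 24.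

**Further compounds**

F1 | step 3 | methyl 3,5-dibromo-6-heptyl-2,4-dihydroxybenzoate | CCCCCCCc1c(Br)c(O)c(Br)c(O)c1C(=O)OC
F2 | step 13 | 4-acetoxy-2-methoxy-6-pentylbenzoic acid | CCCCCc1cc(OC(C)=O)cc(OC)c1C(=O)O
F3 | step 13 | benzyl 4-acetoxy-2-methoxy-6-pentylbenzoate | CCCCCc1cc(OC(C)=O)cc(OC)c1C(=O)OCc1ccccc1
F4 | step 14 | 6-heptyl-2-hydroxy-4-methoxybenzoic acid | CCCCCCCc1cc(OC)cc(O)c1C(=O)O
F5 | step 14 | 5-heptyl-7-methoxy-2,2-dimethyl-4H-1,3-benzodioxin-4-one | CCCCCCCc1cc(OC)cc2OC(C)(C)OC(=O)c12
F6 | step 14 | benzyl 4-[(6-heptyl-2-hydroxy-4-methoxybenzoyl)oxy]-2-methoxy-6-pentylbenzoate | CCCCCCCc1cc(OC)cc(O)c1C(=O)Oc1cc(CCCCC)c(C(=O)OCc2ccccc2)c(OC)c1
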